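**Retrosynthetic overview**

1. The target is a 1-O-acetyl-2-O-acyl-sn-glycerol. The O-3 silyl ether and then the sn-2 ester C–O bond are cut first, giving a C15 (E)-enoic acid and 1-O-acetyl-3-O-TBDPS-sn-glycerol, whose only stereocentre (glycerol C2) is bought with (S)-solketal.
2. The acid (chain C1 = carboxyl to C5, ring C1'–C6') is cut at the C5–C1' bond, between the side-chain CH2 and the tetrasubstituted ring-alkene carbon, into 2,6,6-trimethylcyclohexenyl triflate and a primary alkyl-9-BBN reagent (B-alkyl Suzuki–Miyaura coupling).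
3. The plan rests on one feature: C1' lies between the quaternary gem-dimethyl carbon C6' and the methyl-bearing C2'. The parent ketone, 2,2,6-trimethylcyclohexanone, therefore has one α-hydrogen only and can give a single enol triflate, with the C1'=C2' alkene already in place.
4. The borane partner comes from ethyl (E)-3-methyl-4-oxobut-2-enoate, which supplies the (E)-C2=C3 bond. Wittig methylenation adds C5, and 9-BBN hydroboration of the new vinyl group makes the C5–B bond.
5. Ring order: the only ring, the cyclohexene, is purchased intact; no ring is formed in the route.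

Key step: step 3

Assumption: ketone 1 is used as the racemate (its stereocentre becomes sp2 in step 1), and 9-BBN 6 is drawn as the monomer although it is supplied as the dimer or a THF solution.

**Route**

Step 1
Reactants: 1 2,2,6-trimethylcyclohexanone
Product: 3 enol triflate (2,6,6-trimethylcyclohex-1-en-1-yl trifluoromethanesulfonate), via lithium enolate 2 (not isolated)
Conditions: LiN(iPr)2 (1.2 equiv), THF, −78 → 0 °C; then PhNTf2 (1.2 equiv), 0 °C → rt
Reagents that add atoms: N-phenyl-bis(trifluoromethanesulfonimide), O=S(=O)(N(c1ccccc1)S(=O)(=O)C(F)(F)F)C(F)(F)F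
Why: Because C2 of ketone 1 is quaternary, LiN(iPr)2 can remove only the C6 hydrogen, and O-sulfonylation of the resulting single enolate by PhNTf2 (enol triflate formation) should place the alkene exactly between the future C1' and the methyl-bearing C2'.

Step 2
Reactants: 4 ethyl (E)-3-methyl-4-oxobut-2-enoate
Product: 5 ethyl (E)-3-methylpenta-2,4-dienoate
Conditions: Ph3PCH3Br (1.2 equiv), KOtBu (1.15 equiv), THF, 0 °C; then 4, −78 → 0 °C
Reagents that add atoms: methyltriphenylphosphonium bromide, C[P+](c1ccccc1)(c1ccccc1)c1ccccc1.[Br-]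
Why: Wittig methylenation, in which the non-stabilised ylide should attack the aldehyde much faster than the conjugated ester, while the C2=C3 bond is not a reacting centre and keeps its (E)-geometry.

Step 3
Reactants: 5 ethyl (E)-3-methylpenta-2,4-dienoate; 6 9-borabicyclo[3.3.1]nonane (9-BBN); 3 enol triflate
Product: 8 ethyl (E)-3-methyl-5-(2,6,6-trimethylcyclohex-1-en-1-yl)pent-2-enoate, via alkylborane 7 (not isolated)
Conditions: 5 and 6 (1.5 equiv each, 0.5 M in THF), 0 °C → rt; then 3 (1.0 equiv), PdCl2(dppf)·CH2Cl2 (10 mol%), 3 M aq K3PO4, DMF, 60 °C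
Reagents that add atoms: none
Why: 9-BBN adds its B–H bond across the terminal C4=C5 vinyl group of 5 with boron on the unhindered C5, giving primary alkylborane 7 (ethyl (E)-5-(9-borabicyclo[3.3.1]nonan-9-yl)-3-methylpent-2-enoate); zerovalent palladium, formed in the flask from the divalent palladium precatalyst PdCl2(dppf), then inserts into the C–O bond of triflate 3, the base-activated borate hands its primary alkyl group to palladium, and reductive elimination forges the C5–C1' sp3–sp2 bond. The closest known reaction type is the B-alkyl Suzuki–Miyaura coupling of 9-alkyl-9-BBN reagents with cyclic enol triflates under PdCl2(dppf) and K3PO4, applied here at its hindered limit, a tetrasubstituted alkenyl triflate beside a quaternary carbon. No ring is closed and no stereocentre is created. The step needs chemoselective and regioselective hydroboration of the monosubstituted vinyl group in the presence of the trisubstituted, ester-conjugated C2=C3 bond, which the bulk of 9-BBN and the hindered, electron-poor nature of C2=C3 should secure. The position of the ring alkene is dictated by the triflate and the (E)-geometry of C2=C3 is not touched, while the wide bite angle of dppf favours reductive elimination over β-hydride elimination of the alkylpalladium intermediate. K3PO4 is basic enough to form the borate yet mild enough to leave the ethyl ester intact.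

Step 4
Reactants: 8 ethyl (E)-3-methyl-5-(2,6,6-trimethylcyclohex-1-en-1-yl)pent-2-enoate
Product: 10 (E)-3-methyl-5-(2,6,6-trimethylcyclohex-1-en-1-yl)pent-2-enoic acid, via lithium carboxylate 9 (not isolated)
Conditions: LiOH·H2O (5 equiv), THF/MeOH/H2O, 50 °C; then 1 M HCl to pH 3, 0 °C
Reagents that add atoms: lithium hydroxide, [Li+].[OH-]
Why: Saponification (base-mediated acyl substitution) followed by acidification should give the acid, since aqueous hydroxide neither moves nor isomerises the β,β-disubstituted C2=C3 bond and the ring alkene is inert.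

Step 5
Reactants: 11 (S)-solketal, (S)-(2,2-dimethyl-1,3-dioxolan-4-yl)methanol
Product: 12 (R)-tert-butyl[(2,2-dimethyl-1,3-dioxolan-4-yl)methoxy]diphenylsilane
Conditions: TBDPSCl (1.1 equiv), imidazole (2 equiv), CH2Cl2, 0 °C → rt
Reagents that add atoms: tert-butyl(chloro)diphenylsilane, CC(C)(C)[Si](Cl)(c1ccccc1)c1ccccc1
Why: Imidazole-assisted silyl ether formation at the only free hydroxyl, which leaves the stereocentre untouched (the descriptor changes from S to R only because the CH2OSi arm now outranks the ring CH2O arm).

Step 6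
Reactants: 12 (R)-tert-butyl[(2,2-dimethyl-1,3-dioxolan-4-yl)methoxy]diphenylsilane
Product: 13 (R)-3-[(tert-butyldiphenylsilyl)oxy]propane-1,2-diol (3-O-TBDPS-sn-glycerol)
Conditions: AcOH/H2O (4:1), 45 °C
Reagents that add atoms: none
Why: Acid-catalysed hydrolysis of the isopropylidene acetal cleaves the acetal C–O bonds and not those at C2, so the configuration is retained, and the TBDPS ether is stable to aqueous acetic acid.

Step 7
Reactants: 13 (R)-3-[(tert-butyldiphenylsilyl)oxy]propane-1,2-diol
Product: 14 (R)-3-[(tert-butyldiphenylsilyl)oxy]-2-hydroxypropyl acetate (1-O-acetyl-3-O-TBDPS-sn-glycerol)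
Conditions: AcCl (1.05 equiv), 2,4,6-collidine (2 equiv), CH2Cl2, −78 °C
Reagents that add atoms: acetyl chloride, CC(Cl)=O
Why: Kinetically controlled selective acylation of the primary over the secondary hydroxyl by acetyl chloride with the hindered base 2,4,6-collidine at low temperature, with the stereocentre untouched.

Step 8
Reactants: 10 (E)-3-methyl-5-(2,6,6-trimethylcyclohex-1-en-1-yl)pent-2-enoic acid; 14 (R)-3-[(tert-butyldiphenylsilyl)oxy]-2-hydroxypropyl acetate
Product: 15 (R)-1-acetoxy-3-[(tert-butyldiphenylsilyl)oxy]propan-2-yl (E)-3-methyl-5-(2,6,6-trimethylcyclohex-1-en-1-yl)pent-2-enoate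
Conditions: DCC (1.3 equiv), DMAP (0.2 equiv), CH2Cl2, 0 °C → rt
Reagents that add atoms: none
Why: Steglich esterification, in which DCC activates acid 10 and DMAP transfers the acyl group to the secondary hydroxyl of 14 with retention at C2 (the C2–O bond is not broken), under aprotic conditions cold enough to keep the neighbouring acetate in place.

Step 9
Reactants: 15 (R)-1-acetoxy-3-[(tert-butyldiphenylsilyl)oxy]propan-2-yl (E)-3-methyl-5-(2,6,6-trimethylcyclohex-1-en-1-yl)pent-2-enoate
Product: 16 (S)-1-acetoxy-3-hydroxypropan-2-yl (E)-3-methyl-5-(2,6,6-trimethylcyclohex-1-en-1-yl)pent-2-enoate (target, CNP0305511.1)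
Conditions: HF·pyridine, pyridine, THF, 0 °C → rt; cold aq NaHCO3 work-up
Reagents that add atoms: none
Why: Fluoride-driven desilylation (strong Si–F bond) in a pyridine-buffered medium that should be too mild to shift the enoyl group from O-2 to the freed O-3 hydroxyl or to add to the alkenes, with C2 untouched and S only through the change in substituent priorities.

**Compound list**

1 | 2,2,6-trimethylcyclohexanone (racemic) | CC1CCCC(C)(C)C1=O | starting material
2 | lithium 2,6,6-trimethylcyclohex-1-en-1-olate | CC1=C([O-])C(C)(C)CCC1.[Li+] | intermediate (not isolated)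
3 | 2,6,6-trimethylcyclohex-1-en-1-yl trifluoromethanesulfonate | CC1=C(OS(=O)(=O)C(F)(F)F)C(C)(C)CCC1 | intermediate
4 | ethyl (E)-3-methyl-4-oxobut-2-enoate | CCOC(=O)/C=C(\C)C=O | starting material
5 | ethyl (E)-3-methylpenta-2,4-dienoate | CCOC(=O)/C=C(\C)C=C | intermediate
6 | 9-borabicyclo[3.3.1]nonane (9-BBN) | C1CC2CCCC(C1)B2 | starting material
7 | ethyl (E)-5-(9-borabicyclo[3.3.1]nonan-9-yl)-3-methylpent-2-enoate | CCOC(=O)/C=C(\C)CCB1C2CCCC1CCC2 | intermediate (not isolated)
8 | ethyl (E)-3-methyl-5-(2,6,6-trimethylcyclohex-1-en-1-yl)pent-2-enoate | CCOC(=O)/C=C(\C)CCC1=C(C)CCCC1(C)C | intermediate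
9 | lithium (E)-3-methyl-5-(2,6,6-trimethylcyclohex-1-en-1-yl)pent-2-enoate | [Li+].[O-]C(=O)/C=C(\C)CCC1=C(C)CCCC1(C)C | intermediate (not isolated)
10 | (E)-3-methyl-5-(2,6,6-trimethylcyclohex-1-en-1-yl)pent-2-enoic acid | OC(=O)/C=C(\C)CCC1=C(C)CCCC1(C)C | intermediate
11 | (S)-solketal, (S)-(2,2-dimethyl-1,3-dioxolan-4-yl)methanol | CC1(C)OC[C@H](CO)O1 | starting material
12 | (R)-tert-butyl[(2,2-dimethyl-1,3-dioxolan-4-yl)methoxy]diphenylsilane | CC1(C)OC[C@H](CO[Si](c2ccccc2)(c2ccccc2)C(C)(C)C)O1 | intermediate
13 | (R)-3-[(tert-butyldiphenylsilyl)oxy]propane-1,2-diol | OC[C@H](CO[Si](c1ccccc1)(c1ccccc1)C(C)(C)C)O | intermediate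
14 | (R)-3-[(tert-butyldiphenylsilyl)oxy]-2-hydroxypropyl acetate | CC(=O)OC[C@H](CO[Si](c1ccccc1)(c1ccccc1)C(C)(C)C)O | intermediate
15 | (R)-1-acetoxy-3-[(tert-butyldiphenylsilyl)oxy]propan-2-yl (E)-3-methyl-5-(2,6,6-trimethylcyclohex-1-en-1-yl)pent-2-enoate | CC(=O)OC[C@H](CO[Si](c1ccccc1)(c1ccccc1)C(C)(C)C)OC(=O)/C=C(\C)CCC1=C(C)CCCC1(C)C | intermediate
16 | (S)-1-acetoxy-3-hydroxypropan-2-yl (E)-3-methyl-5-(2,6,6-trimethylcyclohex-1-en-1-yl)pent-2-enoate | CC(=O)OC[C@H](CO)OC(=O)/C=C(\C)CCC1=C(C)CCCC1(C)C | target

**Step count and risks**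

Total step count: 9. Longest linear sequence: 5 steps (for example steps 1, 3, 4, 8, 9; the solketal branch, steps 5–9, is equally long).

Steps most likely to fail:

1. Step 3 (key step). Boron may be delivered in part to the internal carbon C4, or the B–H bond may reduce the dienoate in a conjugate sense. Oxidative addition and transmetalation at the doubly flanked C1' may also be so slow that protodeboronation of the alkylborane and hydrolysis of the triflate outrun the coupling. The fallback sets out from triflate 3 and comes back at ester 8. A Heck reaction of 3 with methyl vinyl ketone (Pd(OAc)2, PPh3, K2CO3, DMF, 70 °C) should give β-ionone F1, a compound that can also be bought, so the fallback may be entered there. Conjugate reduction of its disubstituted enone alkene with [(Ph3P)CuH]6 (wet benzene, rt) should give dihydro-β-ionone F2. Horner–Wadsworth–Emmons olefination of F2 with triethyl phosphonoacetate (NaH, THF, 0 °C → reflux) should then give 8 together with its (Z)-isomer, which would be removed by chromatography before step 4.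

2. Step 9. During the slow cleavage of the TBDPS ether, the work-up or chromatography, the enoyl group may migrate from O-2 to the liberated O-3 hydroxyl, giving the 1,3-diacyl isomer; on long exposure HF may also add to the tetrasubstituted ring alkene. The fallback replaces the silyl ether by a 4-methoxybenzyl ether that is removed oxidatively at neutral pH. It sets out from (S)-solketal 11 and acid 10 and comes back at target 16. Alkylation of 11 (NaH, 4-methoxybenzyl chloride, DMF) should give the PMB ether F3. Hydrolysis of the acetal (AcOH/H2O, 45 °C) should give the diol F4, and selective acetylation (AcCl, 2,4,6-collidine, CH2Cl2, −78 °C) the monoacetate F5. Esterification with 10 (DCC, DMAP, CH2Cl2) should give the diester F6. Oxidative debenzylation with 2,3-dichloro-5,6-dicyano-1,4-benzoquinone (CH2Cl2/pH 7 phosphate buffer, 0 °C) should then release 16.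

3. Step 8. Under DMAP the acetyl group of 14 may shift from O-1 to O-2, and the freed primary hydroxyl would then be acylated to a regioisomeric diester. Slow attack by the flanked secondary hydroxyl may let the activated acid rearrange to the N-acylurea, and γ-deprotonation of the activated acid may scramble the C2=C3 bond. The fallback introduces the acetate only after the enoate, so that no acyl neighbour is present during the esterification. It sets out from diol 13 and comes back at 15. Tin-mediated primary etherification (Bu2SnO, toluene, reflux; then 4-methoxybenzyl chloride, CsF, DMF) should give the PMB ether F7. Esterification with acid 10 (DCC, DMAP, CH2Cl2, rt, extended time) should give the ester F8. Oxidative debenzylation (2,3-dichloro-5,6-dicyano-1,4-benzoquinone, CH2Cl2/pH 7 buffer, 0 °C) should give the primary alcohol F9, which would be acetylated at once (Ac2O, pyridine, 0 °C) to 15.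

**Further compounds**

F1 | step 3 | β-ionone, (E)-4-(2,6,6-trimethylcyclohex-1-en-1-yl)but-3-en-2-one | CC(=O)/C=C/C1=C(C)CCCC1(C)C
F2 | step 3 | dihydro-β-ionone, 4-(2,6,6-trimethylcyclohex-1-en-1-yl)butan-2-one | CC(=O)CCC1=C(C)CCCC1(C)C
F3 | step 9 | (S)-4-{[(4-methoxybenzyl)oxy]methyl}-2,2-dimethyl-1,3-dioxolane | CC1(C)OC[C@H](COCc2ccc(OC)cc2)O1
F4 | step 9 | (R)-3-[(4-methoxybenzyl)oxy]propane-1,2-diol | OC[C@H](COCc1ccc(OC)cc1)O
F5 | step 9 | (S)-2-hydroxy-3-[(4-methoxybenzyl)oxy]propyl acetate | CC(=O)OC[C@H](COCc1ccc(OC)cc1)O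
F6 | step 9 | (S)-1-acetoxy-3-[(4-methoxybenzyl)oxy]propan-2-yl (E)-3-methyl-5-(2,6,6-trimethylcyclohex-1-en-1-yl)pent-2-enoate | CC(=O)OC[C@H](COCc1ccc(OC)cc1)OC(=O)/C=C(\C)CCC1=C(C)CCCC1(C)C
F7 | step 8 | (R)-1-[(tert-butyldiphenylsilyl)oxy]-3-[(4-methoxybenzyl)oxy]propan-2-ol | COc1ccc(COC[C@H](CO[Si](c2ccccc2)(c2ccccc2)C(C)(C)C)O)cc1
F8 | step 8 | (R)-1-[(tert-butyldiphenylsilyl)oxy]-3-[(4-methoxybenzyl)oxy]propan-2-yl (E)-3-methyl-5-(2,6,6-trimethylcyclohex-1-en-1-yl)pent-2-enoate | COc1ccc(COC[C@H](CO[Si](c2ccccc2)(c2ccccc2)C(C)(C)C)OC(=O)/C=C(\C)CCC2=C(C)CCCC2(C)C)cc1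
F9 | step 8 | (R)-1-[(tert-butyldiphenylsilyl)oxy]-3-hydroxypropan-2-yl (E)-3-methyl-5-(2,6,6-trimethylcyclohex-1-en-1-yl)pent-2-enoate | OC[C@H](CO[Si](c1ccccc1)(c1ccccc1)C(C)(C)C)OC(=O)/C=C(\C)CCC1=C(C)CCCC1(C)C
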